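Slowness shows in a table as a column still climbing from row to row, so the two earlier runs are read for that first.

all flasks: G 0.20 M
- midnight: J 0.27 M; D 5 mM; run made earlier
- noon: J 0.42 M; D 5 mM; run made earlier
- flask: J 0.190 M; D 5.0 mM; time 80 min

| run | time / min | Z / % | Q / % |
|---|---|---|---|
| midnight | 12.0 | 54.3 | 11.1 |
| midnight | 25.0 | 53.5 | 11.3 |
| midnight | 40.0 | 53.1 | 11.3 |
| midnight | 50.0 | 53.6 | 11.4 |
| midnight | 60.0 | 53.7 | 11.6 |
| noon | 12.0 | 62.8 | 14.6 |
| noon | 25.0 | 63.4 | 14.0 |
| noon | 40.0 | 63.2 | 15.2 |
| noon | 50.0 | 64.2 | 14.0 |
| noon | 60.0 | 64.2 | 13.4 |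

(standard deviation of a reading: 0.5 percentage points)

- how much Z there is at 80 min, in percent of the G charged
- how much Q there is at 80 min, in percent of the G charged

Row against row, the sum Z + Q moves in the midnight run from 65.4% at 12.0 min to 65.3% at 60.0 min, and in the noon run from 77.4% to 77.6%. Each shift is smaller than the scatter of a reading, 0.5 percentage points, so within that scatter both runs stand still from the first row.

Column against column, the mean sum is 65.0% at midnight and 77.8% at noon, higher with more J. Yet the midnight run stops with G at 0.0700 M and J at 0.140 M, which points to a balance, not a shortage.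

Let x be the concentration of G converted, counting one J per G in either product. Then x/([G][J]) reads 13.2 M⁻¹ at midnight and 13.3 M⁻¹ at noon. Their mean 13.3 M⁻¹ is carried on as the rest quotient K, x/([G][J]) at standstill, an apparent equilibrium constant. The readings also give Q/Z = 0.218.

If the time to standstill scales inversely with J, the 12.0 min of the first midnight row becomes an estimate of 17.1 min for the flask, shorter than 80 min. Solving K for the flask's charges gives x = 0.106 M, which splits into 43.3% Z and 9.46% Q.

The forecast, a little apart from this reckoning, gives 43.4% Z and 9.4% Q, saying “These constant ratios suggest equilibrium”. The flask gives 43.4% Z and 9.56% Q.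

    G + J + D ⇌ Z + D, rate k1*[G]*[J]*[D] forward; the back reaction follows from the equilibrium constant (K = 11.0 M⁻¹, k = 140 M⁻² s⁻¹)
    D ⇌ L (K = 1.70, k = 0.110 s⁻¹)
    Z ⇌ Q (K = 0.220, k = 0.0300 s⁻¹)

The flask is at rest well before 80 min: Q stands at 9.56% at 4.00 min and at 9.56% at 800 min, so ten times the time changes Q by nothing, and Z then stands at 43.4%. The relaxation half-life of G + J and Z by their own step alone, both ways together, is 0.166 min at the asked time and fits 482 times into the flask's run. The flask's Z and Q give a quotient of 13.4 M⁻¹, beside the 13.3 M⁻¹ read from the scattered runs as K. The same flask with 0.32 M of J reckons by K to 57.8% Z, and it holds 57.9%.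

(The data were computed with made-up constants; scatter was added.)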